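Next to green stand three flasks with the same Q and X but more L, and we have to reckon whether that extra L buys more D.

the same everywhere: Q 0.050 M; X 0.25 mM; time 12 min
- green: L 0.0120 M
- red: L 0.0400 M
- teal: L 0.100 M
- ochre: L 0.300 M

    L + L.E → L.L.E (k1 = 1.2 /M/s)
    Q.X ⇌ E (K2 = 0.81, k2 = 64 /s)
    L.E → X + D (k3 = 4.0 /s)
    Q + X ⇌ Q.X (K4 = 60 /M, k4 = 150 /M/s)
    L + E → L.E (k5 = 210 /M/s)

1. amount of D at the end, in percent of the Q charged for green, red, teal, ochre, in this order
2. the shape of the row from first to last (rises all the way / rises, then falls / hardly changes / falls, then rises / falls all the way)

- "hardly changes" means that all values lie within two and a half points (for a concentration: within two and a half percent of the largest)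
- run time (green): 12 min

**The lost share.** X binds Q, Q.X turns into E, and E takes up L to give L.E. L.E then either releases D and X, with constant k_rel = 4.0 /s, or takes a second L, with constant k_loss = 1.2 /M/s, and becomes L.L.E, an off-cycle form that no step returns. Each D costs one L, and each D made at c_L costs k_loss·c_L/k_rel of a catalyst. Summing this while c_L falls from its charge to zero gives the lost share Φ = k_loss·(charged c_L)·(charged c_L)/(2·k_rel·c_X), with c_X the catalyst charged; for Φ below 1 it is the part of the catalyst gone when L has gone. In green it is 0.0864, and we carry this lost share forward.

**Reading it.** Below 1, with L charged below Q, L is the limiting reagent and c_D ends close to the charged c_L. So green, with L pseudo-first-order and halving in about 0.582 min, well within the run, should reach 24.0% of Q. Above 1, the catalyst dies first, at c_D = (charged c_L)·(1 − √(1 − 1/Φ)). Teal, with Φ 6.00, gives 17.4%, and ochre, with Φ 54.0, gives 5.58%.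

**Where it stops.** One number is not enough for red, whose Φ is 0.960, close to 1. With Φ this near 1, we expect L and live catalyst to fall together in red, so the reading time enters, and we commit only to a ceiling of 80.0% for red, the charge of L against the charge of Q.

**The forecast.** It gives 23.9%, 63%, 17.5% and 5.6%, with the shape: rises, then falls. Its grounds for red are “Red sits near the crossover, where the L and the catalyst run out almost together”. It commits to a number for red where we stop at a ceiling.

**The result.** The flasks give 23.9%, 63.8%, 17.5% and 5.59%, with the shape: rises, then falls. Green ends with 8.57% of its catalyst as L.L.E, against a lost share of 8.64%. Red still holds 19.1% of its L at 12.0 min. Red's lost share of 96.0% stands beside 94.4% of the catalyst as L.L.E at 120 min, when 0.169% of its L remains and D has reached 78.9%.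

(The numbers of this flask were drawn at random within sensible limits.)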